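The slowness of the runs at 39 °C is what two chemists argue over: in the gamma run the intermediate stood highest, at 42.2 %, near 10.0 h, while at 47 °C in the zeta run its highest reading, 25.5 %, came near 4.00 h.

| flask | substrate | coupling partner | temperature | remark | time |
|---|---|---|---|---|---|
| eta | 0.15 M | 0.030 M | 39 °C | run made earlier |  |
| alpha | 0.15 M | 0.076 M | 47 °C | run made earlier |  |
| gamma | 0.15 M | 0.14 M | 39 °C | run made earlier |  |
| zeta | 0.16 M | 0.090 M | 47 °C | run made earlier |  |
| Thursday's | 0.15 M | 0.0900 M | 50 °C |  | 12 h |
| Wednesday's | 0.15 M | 0.200 M | 50 °C |  | 12 h |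
| Friday's | 0.15 M | 0.200 M | 35 °C |  | 12 h |
| Tuesday's | 0.10 M | 0.0250 M | 50 °C |  | 12 h |

- eta (time / h: intermediate / %, target / %): 1.33: 4.0, 0.9; 3.00: 7.2, 0.1; 6.00: 11.2, 0; 10.0: 11.6, 0.7; 15.0: 10.4, 1.7
- alpha (time / h: intermediate / %, target / %): 1.50: 16.8, 0.8; 3.00: 22.7, 1.9; 5.00: 22.5, 3.1; 6.00: 21.6, 3.6; 8.00: 17.5, 5.9
- gamma (time / h: intermediate / %, target / %): 2.50: 26.8, 0.7; 5.00: 37.4, 1.4; 8.00: 42.0, 2.0; 10.0: 42.2, 2.9; 15.0: 39.4, 6.4
- zeta (time / h: intermediate / %, target / %): 0.833: 12.8, 0.3; 2.00: 21.9, 1.4; 4.00: 25.5, 1.9; 6.00: 24.4, 5.1; 8.00: 19.8, 4.9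

(standard deviation of a reading: 0.5 percentage points)

- the flasks by amount of intermediate, in percent of the substrate charged, highest first, at 12 h (Thursday's / Wednesday's / Friday's / Tuesday's)
- the same order at 40 min (Thursday's / Wednesday's / Friday's / Tuesday's)
- the amount of intermediate, in percent of the substrate charged of the flask you put first, at 12 h
- the amount of intermediate, in percent of the substrate charged of the flask you put last, at 12 h

The first chemist holds that a flask contains what its charge and its speed give it. With 0.200 M of coupling partner against 0.15 M of substrate, substrate is the limiting reagent in Wednesday's. The first readings of gamma and zeta, taken per unit of coupling partner, show making 2.23 times as fast at the higher temperature, which carried on to 50 °C and 35 °C makes Wednesday's about 4.50 times as fast as Friday's, so she puts Wednesday's first at both times.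

The second chemist solves the two ends of a run, where intermediate grows early and shrinks late, and joins them at the crest time, the hour at which a flask's intermediate stands highest. Eta and gamma, with 0.030 M and 0.14 M of coupling partner, both read highest near 10.0 h, so she treats the crest time as a clock of temperature, which shortens 2.50-fold from 39 °C to 47 °C. Carried along in the same proportion, it gives 15.8 h at 35 °C and 2.84 h at 50 °C. So at 12 h Friday's is still climbing, while the hot flasks are long past their crests, and she puts Friday's first. Her clock gives no heights.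

The forecast sides with her, on the ground that the intermediate “decays first-order, mostly not to target”. It says Friday's > Wednesday's > Thursday's > Tuesday's at 12 h, with 52 % (between 46 % and 57 %) at the top and 6 % (between 4.5 % and 7.5 %) at the bottom, and Wednesday's > Thursday's > Friday's > Tuesday's at 40 min.

The flasks give Friday's > Wednesday's > Thursday's > Tuesday's at 12 h, with 55.9 % and 3.66 %, and Wednesday's > Thursday's > Friday's > Tuesday's at 40 min.

    substrate + coupling partner → intermediate + released group (k = 8.21 × 10⁻⁴ L mol⁻¹ s⁻¹, Ea = 71.0 kJ mol⁻¹)
    intermediate → target (k = 1.86 × 10⁻⁵ s⁻¹, Ea = 117 kJ mol⁻¹)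
    intermediate → decomposed reagent (k = 4.96 × 10⁻⁵ s⁻¹, Ea = 111 kJ mol⁻¹)
    coupling partner → decomposition product (k = 3.89 × 10⁻⁸ s⁻¹, Ea = 115 kJ mol⁻¹)
    target ⇌ isomer of the product (K = 0.560, k = 8.37 × 10⁻⁵ s⁻¹, Ea = 113 kJ mol⁻¹, ΔH = 8.00 kJ mol⁻¹)
    (constants at 50 °C)

So the first chemist is right on the rising side, before the crest time, where Wednesday's 26.8 % stands above Friday's 9.83 %. Friday's, whose crest the clock had put at 15.8 h, was still making intermediate 1.20 times as fast as it used it at 12.0 h. Wednesday's, whose crest the clock had put at 2.84 h, had 31.5 % at 6.00 h and fell to 11.7 % at 12.0 h.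

The earlier runs and the new flask are calculated with constants of no real substance, and the scatter is random.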